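The runs come from a simulation with constants of no real substance; the scatter is artificial.

I charge the summer flask like the winter run, add no product and leave it for 87 min. Before committing, I want to know that the substrate left then will stand clear of the scatter of 0.6 mM.

common to all: coupling partner 240 mM; catalyst 0.400 mM
- winter: substrate 200 mM
- spring: substrate 600 mM
- autumn: substrate 200 mM; product 100 mM
- summer: substrate 200 mM; time 87 min

| winter run: time / min | winter run: [substrate] / mM | spring run: time / min | spring run: [substrate] / mM | autumn run: time / min | autumn run: [substrate] / mM |
|---|---|---|---|---|---|
| 1.0 | 199.4 | 1.0 | 599.8 | 1.0 | 188.6 |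
| 3.2 | 195.2 | 3.2 | 595.0 | 3.2 | 164.7 |
| 6.0 | 189.2 | 6.0 | 579.5 | 6.0 | 135.2 |
| 9.6 | 177.8 | 9.6 | 538.3 | 9.6 | 104.0 |
| 14 | 161.2 | 14 | 468.9 | 14 | 77.0 |
| 18 | 143.8 | 18 | 415.5 | 18 | 58.0 |
| 23 | 120.5 | 23 | 380.3 | 23 | 44.6 |
| 29 | 94.5 | 29 | 365.8 | 29 | 31.2 |

(readings scatter by 0.6 mM)

- reaction order in [substrate] at the outset, round the charge of the winter run, defined at two percent of the substrate turned into product (one fixed amount of product, the same in the runs compared)
- substrate in the summer run at 87 min, as a share of the substrate charged

- Overall: substrate + coupling partner -> product, with catalyst as catalyst.
- Constant volume, constant temperature.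
- What is held in complexes is read along with the free species.
- "The second partner" is coupling partner.
- An order is taken over about fifteen percent of the charge, up and down.

Substrate is the limiting reagent of this charge, and the coupling partner stays 0.0400 M above it. So at one [substrate], the winter and autumn runs also share one [coupling partner], and their [product] differs by 100 mM. I therefore compare the two runs at one [substrate], not at one minute, and I assume that the rest of the rate is the same at the two different times.

The autumn run falls from 188.6 mM to 164.7 mM at 10.9 mM min⁻¹. The winter run crosses nearly that stretch, from 189.2 mM to 161.2 mM, at 3.50 mM min⁻¹. I take [substrate] as 177 mM and [coupling partner] as 217 mM. Dividing the rate difference by these and by the added product gives 1.92 L² mol⁻² min⁻¹. This is my product gain, the extra rate per unit of [substrate]·[coupling partner]·[product], and it is a reading that carries their scatter.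

My own reckoning starts from the last winter interval, whose pseudo-first-order constant reads 0.0405 min⁻¹. At 94.5 mM, the product gain accounts for 0.0273 min⁻¹ of it, leaving 0.0132 min⁻¹, which I assume stays put. As [substrate] nears zero, the gain's part sinks towards 0.0154 min⁻¹. Taking the mean of the two ends over the remaining 58.0 min leaves 12.7 mM, or 6.37% of the charge. That is far above the scatter, so the plan stands.

The forecast says 4.5% and an order of 0.4, holding that “the apparent first-order constant stays near 0.04 min⁻¹”. Mine lets the constant sink, so my share is higher. For the order, I commit to no number of my own.

The summer flask gives 5.72%, and the order comes to 0.33, lower than the forecast's.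

    active catalyst + substrate ⇌ catalyst-substrate complex, settled at all times (1.550 L mol⁻¹)
    catalyst-substrate complex + coupling partner ⇌ ternary complex, settled at all times (52.10 L mol⁻¹)
    ternary complex → product + active catalyst (5.910 min⁻¹)
    catalyst → active catalyst (0.7080 min⁻¹)
    substrate + coupling partner + product → 2 product (2.130 L² mol⁻² min⁻¹)

The spring run, with 3.00 times the substrate, runs 1.5 times as fast as the winter run once 4.00 mM of product is made. At that amount of product, the term that the product gain multiplies, [substrate]·[coupling partner]·[product], stands 3.04 times as high in the spring run as in the winter run.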